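**Plan**
- Retrosynthesis: first the three O‑benzyl groups (catechol and CH2OH) are added back. Then the ArCH2–C3 bond of the oxolan‑3‑ol is cut, giving a 3,4‑dimethoxybenzyl metal and a 4,5‑cis‑oxolan‑3‑one. Then the ring O1–C2 bond is cut (β‑hydroxy chloromethyl ketone), then the ClCH2–C(=O) bond (Weinreb amide), then the C4–C5 bond (aldol).
- Enabling feature: C3 of the oxolane ring is a tertiary carbinol flanked by the ring C2H2 and by C4. The C4–CH2OH and C5–aryl groups lie on the same ring face as the C3–OH. A C3 ketone therefore has one open face, and a benzyl nucleophile entering there gives the target arrangement.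
- Forward order: an Evans aldol builds the C5–C4–C(=O) chain, the imide is converted to a Weinreb amide, and a one‑carbon homologation gives the chloromethyl ketone. A 5‑exo‑tet etherification closes the only ring. The two fragments are then joined at the fully substituted carbon, and hydrogenolysis removes the benzyl groups.
- Stereochemistry: C4 and C5 come from the (R)‑4‑benzyloxazolidinone auxiliary (syn aldol, which becomes 4,5‑cis in the ring). C3 comes from substrate control in the fragment union.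

Key step: step 7

Assumption: metal‑bound adducts that only await protonation on work‑up (boron aldolate, tetrahedral Weinreb adducts, metal alkoxides) are treated as salts of the product and are not numbered. Locants refer to the oxolane ring O1–C2H2–C3(OH)–C4(CH2OH)–C5(aryl), in which the target is (3R,4R,5R) with aryl, CH2OH and OH on one face.

**Step 1**
Reactants: 1 3‑(benzyloxy)propanoic acid; 2 (R)‑4‑benzyloxazolidin‑2‑one
Product: 4 (R)‑4‑benzyl‑3‑[3‑(benzyloxy)propanoyl]oxazolidin‑2‑one, via mixed pivalic anhydride 3 (not isolated)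
Conditions: PivCl, Et3N, THF, −20 → 0 °C; then LiCl, 2, rt
Reagents that add atoms: none
Why: N‑acylation of the oxazolidinone through a mixed pivalic anhydride (LiCl/Et3N protocol) should occur at the unhindered acyl carbon of 3 and creates no stereocentre.

**Step 2**
Reactants: 4 (R)‑4‑benzyl‑3‑[3‑(benzyloxy)propanoyl]oxazolidin‑2‑one; 5 3,4‑bis(benzyloxy)benzaldehyde
Product: 7 (R)‑4‑benzyl‑3‑[(2R,3R)‑3‑[3,4‑bis(benzyloxy)phenyl]‑2‑[(benzyloxy)methyl]‑3‑hydroxypropanoyl]oxazolidin‑2‑one, via dibutylboron Z‑enolate 6 (not isolated)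
Conditions: Bu2BOTf, i‑Pr2NEt, CH2Cl2, 0 °C; then 5, −78 → 0 °C; pH 7 buffer, MeOH, 30% H2O2, 0 °C
Reagents that add atoms: none
Why: In this Evans syn aldol the Z‑boron enolate reacts through a chair Zimmerman–Traxler transition state on the enolate face away from the auxiliary benzyl group, which should set both new centres as the (2R,3R) syn pair that later becomes C4 and C5 of the ring.

**Step 3**
Reactants: 7 the syn aldol imide
Product: 8 (2R,3R)‑3‑[3,4‑bis(benzyloxy)phenyl]‑2‑[(benzyloxy)methyl]‑3‑hydroxy‑N‑methoxy‑N‑methylpropanamide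
Conditions: MeNH(OMe)·HCl, AlMe3, CH2Cl2, 0 °C; then 7, −10 °C → rt; aq. Rochelle salt
Reagents that add atoms: N,O‑dimethylhydroxylamine hydrochloride, CNOC.Cl
Why: Weinreb transamidation with the aluminium amide, assisted by the free β‑hydroxyl, should cleave the exocyclic imide carbonyl without base and so without touching the α‑centre.

**Step 4**
Reactants: 8 the β‑hydroxy Weinreb amide
Product: 9 (2R,3R)‑3‑[3,4‑bis(benzyloxy)phenyl]‑2‑[(benzyloxy)methyl]‑N‑methoxy‑N‑methyl‑3‑[(triethylsilyl)oxy]propanamide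
Conditions: TESCl, imidazole, DMF, 0 °C → rt
Reagents that add atoms: chlorotriethylsilane, CC[Si](CC)(CC)Cl
Why: Silyl ether protection masks the hydroxyl so that it neither quenches the carbenoid of the next step nor opens a retro‑aldol path.

**Step 5**
Reactants: 9 the TES‑protected Weinreb amide
Product: 10 (3R,4R)‑4‑[3,4‑bis(benzyloxy)phenyl]‑3‑[(benzyloxy)methyl]‑1‑chloro‑4‑[(triethylsilyl)oxy]butan‑2‑one
Conditions: ICH2Cl, MeLi·LiBr, THF/Et2O, −78 °C; sat. aq. NH4Cl at −78 °C
Reagents that add atoms: chloroiodomethane, ClCI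
Why: Homologation of a Weinreb amide with chloromethyllithium (halomethyl carbenoid acylation) should stop at the chelated tetrahedral adduct, which prevents over‑addition and keeps the α‑centre from enolising until the cold quench.

**Step 6**
Reactants: 10 the chloromethyl ketone
Product: 12 (4R,5R)‑5‑[3,4‑bis(benzyloxy)phenyl]‑4‑[(benzyloxy)methyl]oxolan‑3‑one, via hydroxy chloromethyl ketone 11 (not isolated)
Conditions: HF·pyridine, pyridine, THF, 0 °C; then excess NaHCO3, NaI (cat.), MeCN, 40 °C; rapid filtration through deactivated silica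
Reagents that add atoms: none
Why: Desilylation followed by intramolecular Williamson etherification (5‑exo‑tet SN2 at the Finkelstein‑activated α‑halo ketone carbon) forms the O1–C2 bond at a CH2 group, so no stereocentre is touched and the syn aldol pair should appear as the 4,5‑cis ring, while bicarbonate is too weak a base for epimerisation or E1cB loss of benzyl alcohol.

**Step 7**
Reactants: 12 the 4,5‑cis‑oxolan‑3‑one; 13 3,4‑dimethoxybenzyl chloride
Product: 16 (3R,4R,5R)‑5‑[3,4‑bis(benzyloxy)phenyl]‑4‑[(benzyloxy)methyl]‑3‑(3,4‑dimethoxybenzyl)oxolan‑3‑ol, via 3,4‑dimethoxybenzylmagnesium chloride 14 (not isolated), via (3,4‑dimethoxybenzyl)cerium dichloride 15 (not isolated)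
Conditions: 13, Mg, THF, 0 °C (slow addition, dilute); anhydrous CeCl3, THF, −78 °C; then 12, THF, −78 °C; aq. NH4Cl
Reagents that add atoms: none
Why: The σ‑benzylcerium reagent 15, formed by transmetalation of Grignard reagent 14, should add in a polar 1,2‑fashion to the cerium‑activated C3 carbonyl of 12, forming the CH2–C3 bond and the fully substituted carbinol in the event that joins the C9 fragment to the oxolane fragment. The closest known reaction type is the Imamoto organocerium addition of Grignard‑derived reagents to easily enolised ketones; no ring is closed. The new C3 centre is set by the substrate: the C4–CH2OBn group next to the carbonyl and the C5 aryl group shield one face of the oxolanone envelope, so the benzyl group should enter from the face bearing H‑4 and H‑5, placing benzyl trans and hydroxyl cis to CH2OBn and aryl, i.e. (3R). The step needs addition to outrun deprotonation at C4, which would epimerise the cis ketone or expel benzyloxide by E1cB; the low basicity and high oxophilicity of cerium at −78 °C should secure this. It also needs attack through the benzylic carbon and not the ortho position of the benzyl metal, which is the normal course with ketones.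

**Step 8**
Reactants: 16 the tribenzyl‑protected oxolan‑3‑ol
Product: 17 (3R,4R,5R)‑5‑(3,4‑dihydroxyphenyl)‑3‑(3,4‑dimethoxybenzyl)‑4‑(hydroxymethyl)oxolan‑3‑ol
Conditions: H2 (1 atm), 10% Pd/C, EtOAc/EtOH, rt, stopped when three equivalents of H2 are taken up
Reagents that add atoms: none
Why: Catalytic hydrogenolysis of the two aryl and one alkyl O‑benzyl ethers in a neutral, acid‑free medium should free catechol and primary alcohol, since O‑benzyl ethers cleave much faster than the ring benzylic C–O bond, and it leaves the methyl ethers, the tertiary alcohol and all three stereocentres untouched.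

**Compound list**
1 | 3‑(benzyloxy)propanoic acid | OC(=O)CCOCc1ccccc1 | starting material
2 | (R)‑4‑benzyloxazolidin‑2‑one | O=C1N[C@H](Cc2ccccc2)CO1 | starting material
3 | 3‑(benzyloxy)propanoic pivalic anhydride (not isolated) | CC(C)(C)C(=O)OC(=O)CCOCc1ccccc1 | intermediate
4 | (R)‑4‑benzyl‑3‑[3‑(benzyloxy)propanoyl]oxazolidin‑2‑one | O=C(CCOCc1ccccc1)N1C(=O)OC[C@H]1Cc1ccccc1 | intermediate
5 | 3,4‑bis(benzyloxy)benzaldehyde | O=Cc1ccc(OCc2ccccc2)c(OCc2ccccc2)c1 | starting material
6 | dibutylboron Z‑enolate of 4 (not isolated) | CCCCB(CCCC)O/C(=C\COCc1ccccc1)N1C(=O)OC[C@H]1Cc1ccccc1 | intermediate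
7 | (R)‑4‑benzyl‑3‑[(2R,3R)‑3‑[3,4‑bis(benzyloxy)phenyl]‑2‑[(benzyloxy)methyl]‑3‑hydroxypropanoyl]oxazolidin‑2‑one (syn aldol) | O[C@@H](c1ccc(OCc2ccccc2)c(OCc2ccccc2)c1)[C@@H](COCc1ccccc1)C(=O)N1C(=O)OC[C@H]1Cc1ccccc1 | intermediate
8 | (2R,3R)‑3‑[3,4‑bis(benzyloxy)phenyl]‑2‑[(benzyloxy)methyl]‑3‑hydroxy‑N‑methoxy‑N‑methylpropanamide | O[C@@H](c1ccc(OCc2ccccc2)c(OCc2ccccc2)c1)[C@@H](COCc1ccccc1)C(=O)N(C)OC | intermediate
9 | (2R,3R)‑3‑[3,4‑bis(benzyloxy)phenyl]‑2‑[(benzyloxy)methyl]‑N‑methoxy‑N‑methyl‑3‑[(triethylsilyl)oxy]propanamide | CC[Si](CC)(CC)O[C@@H](c1ccc(OCc2ccccc2)c(OCc2ccccc2)c1)[C@@H](COCc1ccccc1)C(=O)N(C)OC | intermediate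
10 | (3R,4R)‑4‑[3,4‑bis(benzyloxy)phenyl]‑3‑[(benzyloxy)methyl]‑1‑chloro‑4‑[(triethylsilyl)oxy]butan‑2‑one | CC[Si](CC)(CC)O[C@@H](c1ccc(OCc2ccccc2)c(OCc2ccccc2)c1)[C@@H](COCc1ccccc1)C(=O)CCl | intermediate
11 | (3R,4R)‑4‑[3,4‑bis(benzyloxy)phenyl]‑3‑[(benzyloxy)methyl]‑1‑chloro‑4‑hydroxybutan‑2‑one (not isolated) | O[C@@H](c1ccc(OCc2ccccc2)c(OCc2ccccc2)c1)[C@@H](COCc1ccccc1)C(=O)CCl | intermediate
12 | (4R,5R)‑5‑[3,4‑bis(benzyloxy)phenyl]‑4‑[(benzyloxy)methyl]oxolan‑3‑one (4,5‑cis) | O=C1CO[C@@H](c2ccc(OCc3ccccc3)c(OCc3ccccc3)c2)[C@H]1COCc1ccccc1 | intermediate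
13 | 3,4‑dimethoxybenzyl chloride | COc1ccc(CCl)cc1OC | starting material
14 | 3,4‑dimethoxybenzylmagnesium chloride (not isolated) | COc1ccc(C[Mg]Cl)cc1OC | intermediate
15 | (3,4‑dimethoxybenzyl)cerium dichloride (not isolated) | COc1ccc(C[Ce](Cl)Cl)cc1OC | intermediate
16 | (3R,4R,5R)‑5‑[3,4‑bis(benzyloxy)phenyl]‑4‑[(benzyloxy)methyl]‑3‑(3,4‑dimethoxybenzyl)oxolan‑3‑ol | COc1ccc(C[C@]2(O)CO[C@@H](c3ccc(OCc4ccccc4)c(OCc4ccccc4)c3)[C@H]2COCc2ccccc2)cc1OC | intermediate
17 | (3R,4R,5R)‑5‑(3,4‑dihydroxyphenyl)‑3‑(3,4‑dimethoxybenzyl)‑4‑(hydroxymethyl)oxolan‑3‑ol | COc1ccc(C[C@]2(O)CO[C@@H](c3ccc(O)c(O)c3)[C@H]2CO)cc1OC | target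

**Step count and risks**
Total step count: 8. Longest linear sequence: 8 steps (1 and 2 to 17); the benzyl fragment 13 enters at step 7.

Steps most likely to fail:

1. Step 7. The benzyl metal may act as a base at C4 of the cis ketone, which leads to epimerisation or E1cB loss of benzyl alcohol. Face discrimination may be incomplete, and Wurtz coupling may consume the reagent while the Grignard reagent forms. The fallback sets out from 12 and comes back at 16, and it moves the carbon–carbon bond formation with the arene to an unhindered primary carbon. Chloromethyllithium (ICH2Cl, MeLi·LiBr, THF, −78 °C) is a small, weakly basic carbenoid. It should add to the C3 carbonyl from the same open face to give lithium (3R,4R,5R)‑5‑[3,4‑bis(benzyloxy)phenyl]‑4‑[(benzyloxy)methyl]‑3‑(chloromethyl)oxolan‑3‑olate F1. On warming to room temperature this should close to the spiro‑epoxide (3S,6R,7R)‑6‑[3,4‑bis(benzyloxy)phenyl]‑7‑[(benzyloxy)methyl]‑1,5‑dioxaspiro[2.4]heptane F2, with the epoxide CH2 on the face opposite to CH2OBn and aryl. Copper‑catalysed opening of the epoxide at its CH2 terminus with commercial 3,4‑dimethoxyphenylmagnesium bromide (CuI cat., THF, −30 → 0 °C) should then give 16.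

2. Step 6. During the O‑alkylation the β‑hydroxy ketone may dehydrate to the enone, undergo retro‑aldol cleavage or epimerise at the α‑carbon, and the ring closure may be slow with a neutral hydroxyl. The fallback sets out from 9 and comes back at 12, and it closes the ring by carbenoid O–H insertion under neutral conditions.
   - MeMgBr (THF, 0 °C) should give the methyl ketone (3R,4R)‑4‑[3,4‑bis(benzyloxy)phenyl]‑3‑[(benzyloxy)methyl]‑4‑[(triethylsilyl)oxy]butan‑2‑one F3.
   - Kinetic deprotonation at the methyl group (LiHMDS, THF, −78 °C) and acylation with 2,2,2‑trifluoroethyl trifluoroacetate should give (5R,6R)‑6‑[3,4‑bis(benzyloxy)phenyl]‑5‑[(benzyloxy)methyl]‑1,1,1‑trifluoro‑6‑[(triethylsilyl)oxy]hexane‑2,4‑dione F4.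
   - Detrifluoroacetylative diazo transfer (MsN3, Et3N, H2O, MeCN) should give the diazo ketone (3R,4R)‑4‑[3,4‑bis(benzyloxy)phenyl]‑3‑[(benzyloxy)methyl]‑1‑diazo‑4‑[(triethylsilyl)oxy]butan‑2‑one F5.
   - Buffered desilylation (TBAF/AcOH, THF, 0 °C) should give (3R,4R)‑4‑[3,4‑bis(benzyloxy)phenyl]‑3‑[(benzyloxy)methyl]‑1‑diazo‑4‑hydroxybutan‑2‑one F6.
   - Rh2(OAc)4 (cat., CH2Cl2, rt) should then close the oxolanone 12 by intramolecular O–H insertion, which is expected to outrun ylide formation at the benzyl ether oxygen.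

3. Step 8. Over‑reduction may occur: once the para‑hydroxyl is unmasked, the benzylic C5–O1 ring bond can be hydrogenolysed, and the alkyl benzyl ether cleaves slowly, which lengthens the exposure. The fallback sets out from 16 and comes back at 17 without new intermediates. It is a non‑reductive Lewis‑acid debenzylation with BCl3 and pentamethylbenzene as benzyl‑cation scavenger (CH2Cl2, −78 °C, quench with CHCl3/MeOH). At this temperature the aryl methyl ethers and the ring ether are expected to survive.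

**Further compounds**
F1 | step 7 | lithium (3R,4R,5R)‑5‑[3,4‑bis(benzyloxy)phenyl]‑4‑[(benzyloxy)methyl]‑3‑(chloromethyl)oxolan‑3‑olate | ClC[C@]1([O-])CO[C@@H](c2ccc(OCc3ccccc3)c(OCc3ccccc3)c2)[C@H]1COCc1ccccc1.[Li+]
F2 | step 7 | (3S,6R,7R)‑6‑[3,4‑bis(benzyloxy)phenyl]‑7‑[(benzyloxy)methyl]‑1,5‑dioxaspiro[2.4]heptane | C1[C@]2(O1)CO[C@@H](c3ccc(OCc4ccccc4)c(OCc4ccccc4)c3)[C@H]2COCc2ccccc2
F3 | step 6 | (3R,4R)‑4‑[3,4‑bis(benzyloxy)phenyl]‑3‑[(benzyloxy)methyl]‑4‑[(triethylsilyl)oxy]butan‑2‑one | CC[Si](CC)(CC)O[C@@H](c1ccc(OCc2ccccc2)c(OCc2ccccc2)c1)[C@@H](COCc1ccccc1)C(C)=O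
F4 | step 6 | (5R,6R)‑6‑[3,4‑bis(benzyloxy)phenyl]‑5‑[(benzyloxy)methyl]‑1,1,1‑trifluoro‑6‑[(triethylsilyl)oxy]hexane‑2,4‑dione | CC[Si](CC)(CC)O[C@@H](c1ccc(OCc2ccccc2)c(OCc2ccccc2)c1)[C@@H](COCc1ccccc1)C(=O)CC(=O)C(F)(F)F
F5 | step 6 | (3R,4R)‑4‑[3,4‑bis(benzyloxy)phenyl]‑3‑[(benzyloxy)methyl]‑1‑diazo‑4‑[(triethylsilyl)oxy]butan‑2‑one | CC[Si](CC)(CC)O[C@@H](c1ccc(OCc2ccccc2)c(OCc2ccccc2)c1)[C@@H](COCc1ccccc1)C(=O)C=[N+]=[N-]
F6 | step 6 | (3R,4R)‑4‑[3,4‑bis(benzyloxy)phenyl]‑3‑[(benzyloxy)methyl]‑1‑diazo‑4‑hydroxybutan‑2‑one | O[C@@H](c1ccc(OCc2ccccc2)c(OCc2ccccc2)c1)[C@@H](COCc1ccccc1)C(=O)C=[N+]=[N-]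
F0 | step 8 | none | none
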